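**Strategy.** Ring C (C8, C9, C11, C12, C13, C14; ent-kaurane numbering) is cut across C8–C14 and C9–C11. Its three unsubstituted methylenes and the C13 methine map onto buta-1,3-diene. C8, flanked by the C7 lactone carbonyl and the C15 carbonyl, maps onto a doubly activated C8=C9 dienophile. One Diels–Alder reaction on a spiro 3-formyl-5,6-dihydropyran-2-one (rings A and B, formed in situ from a selenide) should close ring C cis-fused to lactone ring B and set the C8 quaternary centre and C9. The residual C12=C13 alkene then accepts a C16 vinyl radical to close ring D.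

Key step: step 9

Remark on numbering: ring A = C1(=O), C2=C3, C4(Me2), C5, C10; lactone ring B = C10, C20, O, C7, C8, C9; ring C = C8, C9, C11, C12, C13, C14; ring D = C8, C14, C13, C16, C15; C6 and C17 are the two CH2OH carbons.
In step 2 the ligand enantiomer used is the one that delivers the (S) configuration at C5.

Step 1
Reactants: 1 4,4-dimethylcyclohex-2-en-1-one
Product: 2 4,4-dimethylcyclohexa-2,5-dien-1-one
Conditions: DDQ (1.5 equiv), 1,4-dioxane, reflux
Reagents that add atoms: none
Why: DDQ dehydrogenation of an enone on its saturated side is a standard route to 4,4-disubstituted cyclohexa-2,5-dienones, and the gem-dimethyl group prevents aromatisation.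

Step 2
Reactants: 2 4,4-dimethylcyclohexa-2,5-dien-1-one; 3 (chloromethyl)(isopropoxy)dimethylsilane
Product: 5 (S)-5-(hydroxymethyl)-4,4-dimethylcyclohex-2-en-1-one, via silylmethyl ketone 4 (not isolated)
Conditions: 3 + Mg (THF) to the Grignard reagent; CuBr·SMe2 (5 mol %), enantiopure Josiphos (6 mol %), t-BuOMe, −78 °C; then KF, KHCO3, 30 % H2O2, THF/MeOH, 23 °C
Reagents that add atoms: hydrogen peroxide, OO
Why: Copper-catalysed enantioselective conjugate addition of a Grignard reagent should differentiate the two enantiotopic faces of either enone arm of the prochiral dienone, the chiral diphosphine–copper complex setting C5, and Tamao–Fleming oxidation then replaces silicon by hydroxyl (hydroxymethyl anion equivalent).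

Step 3
Reactants: 5 (S)-5-(hydroxymethyl)-4,4-dimethylcyclohex-2-en-1-one
Product: 6 (S)-5-{[(tert-butyldimethylsilyl)oxy]methyl}-4,4-dimethylcyclohex-2-en-1-one
Conditions: TBSCl, imidazole, DMF, 23 °C
Reagents that add atoms: tert-butyldimethylsilyl chloride, CC(C)(C)[Si](C)(C)Cl
Why: Standard silylation of a primary alcohol; the ether is later removed by mild acid in step 11.

Step 4
Reactants: 6 (S)-5-{[(tert-butyldimethylsilyl)oxy]methyl}-4,4-dimethylcyclohex-2-en-1-one
Product: 7 (Z)-6-(hydroxymethylene) derivative of 6 (chelated enol of the C10 formyl ketone)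
Conditions: NaH, HCO2Et, THF, 0 → 23 °C; aq. HCl work-up
Reagents that add atoms: ethyl formate, CCOC=O
Why: Claisen-type formylation can occur only at C10, the single enolisable position (C2 is vinylic, C4 quaternary), and brings in C20 at the aldehyde level.

Step 5
Reactants: 7 (Z)-6-(hydroxymethylene) derivative of 6; 8 methyl acrylate
Product: 9 methyl 3-[6-{[(tert-butyldimethylsilyl)oxy]methyl}-1-formyl-5,5-dimethyl-2-oxocyclohex-3-en-1-yl]propanoate (propanoate chain trans and formyl cis to the C5 substituent)
Conditions: DBU (0.2 equiv), MeCN, 23 °C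
Reagents that add atoms: none
Why: Michael addition of the acidic 2-formyl ketone creates the C10 quaternary centre; the acrylate should approach the planar enolate anti to the adjacent C5 CH2OTBS group, so C9 ends trans and C20 cis to C6.

Step 6
Reactants: 9 methyl 3-[6-{[(tert-butyldimethylsilyl)oxy]methyl}-1-formyl-5,5-dimethyl-2-oxocyclohex-3-en-1-yl]propanoate
Product: 11 11-{[(tert-butyldimethylsilyl)oxy]methyl}-10,10-dimethyl-2-oxaspiro[5.5]undec-8-ene-3,7-dione (rings A and B), via hydroxy ester 10 (not isolated)
Conditions: NaBH4, CH2Cl2/MeOH, −78 °C; AcOH quench; then PPTS (cat.), toluene, 50 °C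
Reagents that add atoms: none
Why: At −78 °C borohydride should reduce the aldehyde much faster than the conjugated C1 ketone (flanked by quaternary C10) or the ester, and the C20 alcohol then closes the six-membered lactone on the C7 ester by acid-catalysed transesterification.

Step 7
Reactants: 11 spirolactone (rings A and B)
Product: 12 (Z)-4-(hydroxymethylene) derivative of 11 (C15 attached to C8; chelated enol)
Conditions: LiHMDS (2.2 equiv), THF, −78 °C; CF3CH2OCHO, −78 → 0 °C; aq. NH4Cl
Reagents that add atoms: 2,2,2-trifluoroethyl formate, O=COCC(F)(F)F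
Why: C8–H is the only acidic C–H (the C1 ketone is non-enolisable and LiHMDS cannot reduce it), and kinetic Claisen formylation at low temperature gives the stabilised formyl-lactone enolate without retro-Michael opening at C9–C10.

Step 8
Reactants: 12 hydroxymethylene lactone
Product: 13 4-formyl-4-(phenylselanyl) lactone (C8 bears CHO and SePh; C8 epimers)
Conditions: PhSeCl, pyridine, CH2Cl2, 0 °C
Reagents that add atoms: benzeneselenenyl chloride, Cl[Se]c1ccccc1
Why: Electrophilic α-selenenylation of the enolised 1,3-dicarbonyl unit occurs at C8; its configuration is irrelevant because C8 becomes sp2 in step 9.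

Step 9
Reactants: 13 4-formyl-4-(phenylselanyl) lactone; 14 buta-1,3-diene
Product: 17 cis-fused ring B/C lactone aldehyde (C15 formyl on quaternary C8; C12=C13 alkene), via selenoxide 15 (not isolated), via formyl dienophile 16 (not isolated)
Conditions: 30 % H2O2, CH2Cl2, 0 °C; cold aqueous wash; then buta-1,3-diene (10 equiv), CH2Cl2, sealed tube, 0 → 23 °C
Reagents that add atoms: none
Why: Oxidation gives selenoxide 15, whose syn-elimination across C8–C9 unveils the 3-formyl-5,6-dihydropyran-2-one 16 with C8=C9 activated by both the C7 lactone carbonyl and the C15 formyl group; s-cis butadiene then adds in a concerted, asynchronous normal-demand [4+2] cycloaddition in which the C9–C11 bond runs ahead of the C8–C14 bond. The closest known reaction type is the Diels–Alder reaction of 2-formyl- and 2-alkoxycarbonyl-cycloalk-2-enones generated in situ by selenoxide elimination, which add simple dienes at or below room temperature even next to a quaternary γ-carbon. Ring C (C8, C9, C11, C12, C13, C14) is closed by intermolecular [4+2] cycloaddition, suprafacial on the dienophile, so it is necessarily cis-fused to lactone ring B. C8 and C9 are set together: their relative configuration follows from the suprafacial addition, and their sense relative to C10 from the spiro ring, the diene passing the flat C1 carbonyl side of the lactone and avoiding the face screened by the C5 branch (CH2OTBS next to the gem-dimethyl group). The step needs chemoselectivity for C8=C9 over the ring A enone C2=C3 (geminal double activation against a singly activated neopentyl enone), carbon–carbon over oxadiene periselectivity (normal for an unpolarised diene) and facial selectivity (the C5 branch); regioselectivity does not arise because the diene is symmetric.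

Step 10
Reactants: 17 cis-fused ring B/C lactone aldehyde; 18 ethynylmagnesium bromide
Product: 19 propargylic alcohol (C15 carbinol bearing the C16≡C17 ethynyl group; C15 epimers)
Conditions: THF, −78 °C; aq. NH4Cl
Reagents that add atoms: none
Why: 1,2-Addition of the alkynyl Grignard reagent goes to the aldehyde, the most electrophilic carbonyl (the C1 ketone is conjugated and neopentyl, the lactone less reactive); the C15 configuration does not matter because C15 is oxidised in step 12.

Step 11
Reactants: 19 propargylic alcohol
Product: 21 15-hydroxy-16-methylene diol with the bicyclo[3.2.1]octane (rings C and D) closed and C6–OH free, via vinylstannane 20 (not isolated)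
Conditions: Bu3SnH (1.5 equiv), AIBN (0.2 equiv), benzene (0.02 M), 80 °C; then PPTS, MeOH, 40 °C
Reagents that add atoms: none
Why: In this stannyl-radical enyne cyclization the tin radical adds to terminal C17, the C16 vinyl radical closes 5-exo-trig onto C13 (the two-carbon bridge can only form on the face of ring C that carries C15, which fixes C13), Bu3SnH reduces the C12 radical, and mild acid then effects protodestannylation and cleaves the primary silyl ether.

Step 12
Reactants: 21 15-hydroxy-16-methylene diol
Product: 22 15-oxo-16-methylene enone (C6–OH free)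
Conditions: MnO2 (excess), CH2Cl2, 23 °C
Reagents that add atoms: none
Why: Manganese dioxide oxidises the allylic C15 alcohol selectively and leaves the primary, non-allylic C6 alcohol untouched.

Step 13
Reactants: 22 15-oxo-16-methylene enone
Product: 23 CNP0505075.1 (target)
Conditions: PMe3 (10 mol %), THF/H2O (1:1), 23 °C, until C16 has equilibrated
Reagents that add atoms: water, O
Why: Phosphine-catalysed oxa-Michael addition of water should take place at C17 of the strained exocyclic enone only (the ring A enone is blocked at C3 by the gem-dimethyl group), and C16 equilibrates through the enol so that CH2OH takes the exo position, syn to the C14 bridge and away from the C11–C12 bridge.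

**Compound list**

1 | 4,4-dimethylcyclohex-2-en-1-one | CC1(C)CCC(=O)C=C1 | starting material
2 | 4,4-dimethylcyclohexa-2,5-dien-1-one | CC1(C)C=CC(=O)C=C1 | intermediate
3 | (chloromethyl)(isopropoxy)dimethylsilane | ClC[Si](C)(C)OC(C)C | starting material
4 | (S)-5-{[isopropoxy(dimethyl)silyl]methyl}-4,4-dimethylcyclohex-2-en-1-one (not isolated) | CC1(C)C=CC(=O)C[C@@H]1C[Si](C)(C)OC(C)C | intermediate
5 | (S)-5-(hydroxymethyl)-4,4-dimethylcyclohex-2-en-1-one | CC1(C)C=CC(=O)C[C@@H]1CO | intermediate
6 | (S)-5-{[(tert-butyldimethylsilyl)oxy]methyl}-4,4-dimethylcyclohex-2-en-1-one | CC1(C)C=CC(=O)C[C@@H]1CO[Si](C)(C)C(C)(C)C | intermediate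
7 | (Z)-5-{[(tert-butyldimethylsilyl)oxy]methyl}-6-(hydroxymethylene)-4,4-dimethylcyclohex-2-en-1-one, C5 as in 6 | CC1(C)C=CC(=O)/C(=C\O)[C@@H]1CO[Si](C)(C)C(C)(C)C | intermediate
8 | methyl acrylate | C=CC(=O)OC | starting material
9 | methyl 3-[6-{[(tert-butyldimethylsilyl)oxy]methyl}-1-formyl-5,5-dimethyl-2-oxocyclohex-3-en-1-yl]propanoate, propanoate chain trans and formyl cis to the CH2OTBS group | CC1(C)C=CC(=O)[C@@](C=O)(CCC(=O)OC)[C@@H]1CO[Si](C)(C)C(C)(C)C | intermediate
10 | methyl 3-[6-{[(tert-butyldimethylsilyl)oxy]methyl}-1-(hydroxymethyl)-5,5-dimethyl-2-oxocyclohex-3-en-1-yl]propanoate (not isolated) | CC1(C)C=CC(=O)[C@@](CO)(CCC(=O)OC)[C@@H]1CO[Si](C)(C)C(C)(C)C | intermediate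
11 | 11-{[(tert-butyldimethylsilyl)oxy]methyl}-10,10-dimethyl-2-oxaspiro[5.5]undec-8-ene-3,7-dione, lactone CH2O (C20) cis and C9 trans to the CH2OTBS group | CC1(C)C=CC(=O)[C@]2(COC(=O)CC2)[C@@H]1CO[Si](C)(C)C(C)(C)C | intermediate
12 | (Z)-4-(hydroxymethylene) derivative of 11 (enol of the C8 formyl lactone) | CC1(C)C=CC(=O)[C@]2(COC(=O)/C(=C\O)C2)[C@@H]1CO[Si](C)(C)C(C)(C)C | intermediate
13 | 11-{[(tert-butyldimethylsilyl)oxy]methyl}-10,10-dimethyl-3,7-dioxo-4-(phenylselanyl)-2-oxaspiro[5.5]undec-8-ene-4-carbaldehyde, mixture at C8 | CC1(C)C=CC(=O)[C@]2(COC(=O)C(C=O)([Se]c3ccccc3)C2)[C@@H]1CO[Si](C)(C)C(C)(C)C | intermediate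
14 | buta-1,3-diene | C=CC=C | starting material
15 | selenoxide of 13 (not isolated) | CC1(C)C=CC(=O)[C@]2(COC(=O)C(C=O)([Se](=O)c3ccccc3)C2)[C@@H]1CO[Si](C)(C)C(C)(C)C | intermediate
16 | 11-{[(tert-butyldimethylsilyl)oxy]methyl}-10,10-dimethyl-3,7-dioxo-2-oxaspiro[5.5]undeca-4,8-diene-4-carbaldehyde (C8=C9 dienophile, not isolated) | CC1(C)C=CC(=O)[C@]2(COC(=O)C(C=O)=C2)[C@@H]1CO[Si](C)(C)C(C)(C)C | intermediate
17 | Diels–Alder adduct: cyclohexene ring C (C12=C13) cis-fused to lactone ring B, formyl (C15) on quaternary C8, C11 and C14 on the lactone face syn to C1 | CC1(C)C=CC(=O)[C@]2(COC(=O)[C@@]3(C=O)CC=CC[C@H]32)[C@@H]1CO[Si](C)(C)C(C)(C)C | intermediate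
18 | ethynylmagnesium bromide | C#C[Mg]Br | starting material
19 | propargylic alcohol from 17 (C8–CH(OH)–C≡CH, C15 epimers) | CC1(C)C=CC(=O)[C@]2(COC(=O)[C@@]3(C(O)C#C)CC=CC[C@H]32)[C@@H]1CO[Si](C)(C)C(C)(C)C | intermediate
20 | bicyclo[3.2.1]octane vinylstannane (C17–SnBu3 on the exocyclic C16=C17 alkene, C15–OH, TBS ether; not isolated) | CC1(C)C=CC(=O)[C@]2(COC(=O)[C@@]34C[C@@H](CC[C@H]32)C(=C[Sn](CCCC)(CCCC)CCCC)C4O)[C@@H]1CO[Si](C)(C)C(C)(C)C | intermediate
21 | 15-hydroxy-16-methylene tetracycle with free C6–OH (C15 epimers) | CC1(C)C=CC(=O)[C@]2(COC(=O)[C@@]34C[C@@H](CC[C@H]32)C(=C)C4O)[C@@H]1CO | intermediate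
22 | 15-oxo-16-methylene tetracycle with free C6–OH | CC1(C)C=CC(=O)[C@]2(COC(=O)[C@@]34C[C@@H](CC[C@H]32)C(=C)C4=O)[C@@H]1CO | intermediate
23 | CNP0505075.1 (1,15-dioxo-6,17-dihydroxy-7,20-lactone of the 6,7-seco-ent-kaur-2-ene skeleton, 16-CH2OH exo) | CC1(C)C=CC(=O)[C@]2(COC(=O)[C@@]34C[C@@H](CC[C@H]32)[C@H](CO)C4=O)[C@@H]1CO | target

**Total step count:** 13. **Longest linear sequence:** 13 steps (1 → 23).

**Steps most likely to fail**

Step 9. The cycloaddition at the neopentyl C9 terminus may be slower than decay of the formyl dienophile (hetero-dimerisation, hydration), and the diene may approach the lactone face with eroded facial selectivity. The fallback sets out from 13: after the same oxidation, the dienophile is intercepted at −40 °C by the far more nucleophilic 2-(trimethylsilyloxy)buta-1,3-diene, whose CH2 terminus bonds to the electrophilic C9 and gives the C12 silyl enol ether adduct F1 with the double bond already at C12=C13. CsF and PhNTf2 convert it regiospecifically into the C12 enol triflate F2, and Pd(OAc)2/PPh3 with HCO2H/Et3N removes the triflate reductively. The route is rejoined at 17.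

Step 2. Transfer of the α-silyl alkyl group from copper may be sluggish, or enantiotopic-face discrimination on the dienone may be poor. The fallback sets out from 2: rhodium-catalysed asymmetric conjugate addition of potassium vinyltrifluoroborate ([Rh(acac)(C2H4)2], BINAP, dioxane/H2O) gives (R)-4,4-dimethyl-5-vinylcyclohex-2-en-1-one F3. Ozonolysis of the vinyl group at −78 °C in CH2Cl2/MeOH gives (S)-2,2-dimethyl-5-oxocyclohex-3-ene-1-carbaldehyde F4, which is reduced in the same flask with NaBH4 at −78 °C before C5 can epimerise. The route is rejoined at 5.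

Step 13. The hydration may stop at an unfavourable equilibrium, the basic medium may cause retro-aldol loss of formaldehyde or retro-Claisen opening at C8–C15, and C16 may remain as the kinetic epimer. The fallback sets out from 22: copper-catalysed conjugate borylation (B2pin2, CuCl, NaOt-Bu, DPEphos, MeOH/THF) gives the 17-pinacolboryl ketone F5. Oxidation with NaBO3 in THF/H2O followed by brief exposure to Et3N to equilibrate C16 rejoins the route at 23.

**Further compounds**

F1 | step 9 | C12 trimethylsilyl enol ether analogue of 17 (C12–OSiMe3, C12=C13) | CC1(C)C=CC(=O)[C@]2(COC(=O)[C@@]3(C=O)CC=C(O[Si](C)(C)C)C[C@H]32)[C@@H]1CO[Si](C)(C)C(C)(C)C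
F2 | step 9 | C12 enol triflate analogue of 17 | CC1(C)C=CC(=O)[C@]2(COC(=O)[C@@]3(C=O)CC=C(OS(=O)(=O)C(F)(F)F)C[C@H]32)[C@@H]1CO[Si](C)(C)C(C)(C)C
F3 | step 2 | (R)-4,4-dimethyl-5-vinylcyclohex-2-en-1-one | CC1(C)C=CC(=O)C[C@@H]1C=C
F4 | step 2 | (S)-2,2-dimethyl-5-oxocyclohex-3-ene-1-carbaldehyde | CC1(C)C=CC(=O)C[C@@H]1C=O
F5 | step 13 | 17-(pinacolboryl) ketone from 22 (C16 epimers) | CC1(C)C=CC(=O)[C@]2(COC(=O)[C@@]34C[C@@H](CC[C@H]32)C(CB5OC(C)(C)C(C)(C)O5)C4=O)[C@@H]1CO
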